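## The problem

Eremophilane numbering is used throughout: ring A is C1–C5 and C10, ring B is C5–C10, C11/C12 is the acetyl group on C7, and β is the face of the C5 methyl group.

- Target 12 is a cis-fused 13-nor-eremophilane with five contiguous stereocentres, C3–C4–C5–C10–C9. The all-carbon quaternary C5 sits next to the tertiary carbinol C10.
- 3-OAc, 4-Me, 5-Me and 10-OH are all β; the 9-angelate is α, trans to the 10-hydroxyl.
- Ring B is at its full oxidation level. C6=C7 carries both the ring ketone C8 and the acetyl carbon C11 (a 2-acyl enone and strong Michael acceptor), C9 carries an acyloxy group and C10 a hydroxyl.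
- Groups that will not survive rough treatment:
  - the β-ketol C8/C10 (dehydration to the cross-conjugated dienone, retro-aldol);
  - the angelate (Z to E once the acid is activated as an acyl donor);
  - the two different esters, which allow no hydrolysis step once both are in place;
  - the doubly activated C6=C7 bond (nucleophiles, reductants).
- The stereocentres can be relayed from one absolute event: C3/C4 by an endo rule, C4 to C5 by anti attack, C5 to C10 by a tether, C10 to C9 by inversion at an epoxide.
- The feature that makes the key step possible: C8–C9–C10 is an aldol array, and C7 carries two acyl carbons (C8 inside ring B, C11 outside). Before the C9–C10 bond exists these are two identical acetyl groups on the formyl-level carbon C6. Ring B is therefore the undehydrated aldol adduct of a C10 ketone whose α-carbon C5 carries a diacetylvinyl group, and C6–C9 plus C11/C12 is the commercial reagent 5.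
- A second feature: the 3-acetoxy group is one Baeyer–Villiger oxidation away from a C3 acetyl group, which makes ring A a Diels–Alder adduct of 2 and 3.

## Retrosynthesis

**12 to 10 + 11.** The C9–O bond to the angelate is cut. Opening the 9β,10β-epoxy ketone 10 with angelic acid 11 at C9 is stereospecific (inversion gives 9α-O trans to 10β-OH). It also uses the acid as a nucleophile, so no activated angeloyl species is ever made. The neighbouring cut, acylation of a 9,10-diol, needs a separate stereoselective hydroxylation and an acyl activation that risks Z to E isomerisation. The forward step needs SN2 attack at the α-keto carbon C9 and not at tertiary C10.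

**10 to 8.** The C9–O bond of the epoxide is cut. The epoxide oxygen is the aldol oxygen of ketol 8, so only a leaving group at C9 is needed (bromide 9), and closure is possible only on the β face. The forward step asks for enol bromination at the ring methylene C9 in preference to the acetyl methyl C12.

**8 to 7.** The C3–O bond is traced back to a C3–acetyl bond (Baeyer–Villiger). The acetate carbons then come from 3, and the configuration at C3 is kept. The oxidation is placed after ring B is closed because C10 is then a carbinol and no longer a ketone that would compete.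

**7 to 4 + 5 (key).** C5–C6 and C9–C10 are cut together. Cutting only C9–C10 leaves the hard quaternary centre in the precursor. Cutting the same two bonds with 3 as the four-carbon partner gives a skeleton at the wrong oxidation level without C6=C7, the C7 acetyl or a retained C10–OH. With 5, ring B arrives with C6=C7, the C8 ketone, the C7 acetyl and the C10 hydroxyl in place. The precursor 4 is monocyclic with two stereocentres. The forward reaction must form the C5 quaternary centre anti to the C4 methyl group and stop at the ketol.

**4 to 2 + 3.** C1–C2 and C3–C4 are cut (Diels–Alder). This gives the tetrasubstituted enol ether C10=C5 regiospecifically, which enolisation of a 2,3-dimethylcyclohexanone would not. It sets C3/C4 cis by the endo rule, and a chiral Lewis acid sets the absolute configuration. Both components are acyclic.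

**2 to 1.** The O–Si bond is cut; 2 is the kinetic silyl dienol ether of the commercial enone 1.

## Roads not taken

**Alternative 1:** Cut C5–C6 and C9–C10 in the classical way.
- Forward key step: amino-acid-catalysed Robinson annulation of 2-methylcyclohexane-1,3-dione A1 with 3 to the (S)-Wieland–Miescher ketone A2.
- A2 carries only C5.
- The annulation dehydrates the very hydroxyl the target keeps, so C10–O and C9–O must be put back by a β-selective epoxidation of a dienone. Once the acetyl group is on C7, C6=C7 is the better acceptor for that epoxidation.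
- The C4 carbonyl has to become a 4β-methyl group with a new 3β-oxygen (olefination, allylic oxidation, face-selective hydrogenation).
- C6=C7 and the C7 acetyl need a dehydrogenation and an acylation.
- Most of the steps would be redox and functional-group changes. The chosen plan brings every fragment in at its final oxidation level.

**Alternative 2:** Cut C1–C10 and C4–C5, building ring A on a ring-B quinone.
- Forward key step: Diels–Alder reaction of 2-methoxy-5-methylbenzoquinone A3 with the silyloxydiene A4 to the cis-fused adduct A5.
- The leading bond would have to join two methyl-bearing carbons, so regiocontrol is uncertain.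
- The endo rule places the C4 methyl anti to the C5 methyl (the 4-epi series).
- C10 is a CH that must be hydroxylated later, the C6 carbonyl must be removed with transposition, the C9 ketone reduced to the α-alcohol, and the C7 acetyl added.
- The chosen plan sets C5 and C10 with their final substituents in one step.

**Alternative 3:** Cut C4–C5, closing ring A onto an aromatic ring B.
- Forward key step: para-alkylative dearomatisation of the phenol mesylate A6 to the cross-conjugated dienone A7.
- C-alkylation by a secondary mesylate at a substituted para position must beat O-alkylation and elimination.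
- The C3/C4 stereocentres have to be built into the side chain first.
- C9=C10 of A7 must then be oxidised on the β face while the doubly activated C6=C7 is the more reactive alkene toward peroxide nucleophiles.
- The chosen plan gets the C10 oxygen from the aldol step itself.

Key step: step 3

Remarks on the chemistry:
- The sense of induction of the (R)-oxazaborolidinium catalyst with 3 (diene to the Re face of C-α) is assigned by analogy with acrylate dienophiles. The antipodal catalyst is used if the sense proves opposite.
- Compounds 1, 3, 5 and 11 are taken as commercial.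

## Route

Step 1
Reactants: 1 (3E)-3-methylpent-3-en-2-one
Product: 2 tert-butyl(dimethyl){[(3E)-3-methylpenta-1,3-dien-2-yl]oxy}silane
Conditions: TBSOTf, Et3N, CH2Cl2, 0 °C
Reagents that add atoms: tert-butyldimethylsilyl trifluoromethanesulfonate, CC(C)(C)[Si](C)(C)OS(=O)(=O)C(F)(F)F
Why: Silyl enol ether formation by soft enolisation removes an α'-proton of the acetyl group and gives the cross-conjugated 2-silyloxydiene; the trisubstituted C=C is untouched, so the terminal methyl stays in the outside (E) position needed for step 2.

Step 2
Reactants: 2 tert-butyl(dimethyl){[(3E)-3-methylpenta-1,3-dien-2-yl]oxy}silane; 3 but-3-en-2-one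
Product: 4 1-[(1S,2S)-4-{[tert-butyl(dimethyl)silyl]oxy}-2,3-dimethylcyclohex-3-en-1-yl]ethan-1-one
Conditions: chiral oxazaborolidinium triflimide from (R)-α,α-diphenylprolinol and o-tolylboronic acid (10 mol %), CH2Cl2, −78 → −40 °C
Reagents that add atoms: none
Why: Catalytic enantioselective Diels–Alder reaction; the silyloxy group makes the diene CH2 the nucleophilic terminus, which bonds to C-β of 3 and places acetyl 1,4 to OSi; the endo transition state puts the outside methyl and the acetyl cis (C4/C3), and the catalyst, by directing the diene to the Re face of C-α of 3, should set both centres S; the tetrasubstituted enol ether C10=C5 forms regiospecifically.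

Step 3
Reactants: 4 1-[(1S,2S)-4-{[tert-butyl(dimethyl)silyl]oxy}-2,3-dimethylcyclohex-3-en-1-yl]ethan-1-one; 5 3-(ethoxymethylidene)pentane-2,4-dione
Product: 7 (4aS,5S,6S,8aS)-3,6-diacetyl-8a-hydroxy-4a,5-dimethyl-4a,5,6,7,8,8a-hexahydronaphthalen-2(1H)-one, via diacetylvinyl ketone 6 (not isolated)
Conditions: TiCl4 (1.1 equiv), CH2Cl2, −78 °C; then i-Pr2NEt (2.5 equiv), −78 → −20 °C; aq. NH4Cl
Reagents that add atoms: none
Why: TiCl4 chelates the two carbonyls of 5 and makes its ethoxymethylene carbon an oxocarbenium-like electrophile; the enol ether carbon C5 of 4 adds to it (Mukaiyama–Michael addition) and loss of ethoxide from the titanium diketonate gives 6, after which the amine enolises one titanium-bound acetyl group and its carbon C9 adds to the C10 ketone. The closest known reaction types are the Lewis-acid addition–elimination of silyl enol ethers to alkoxymethylene 1,3-dicarbonyl compounds (as used in pyranone and phenol annulations) and the ketol stage of the Robinson annulation. Ring B closes by a 6-(enolendo)-exo-trig aldol addition. C5 is set by axial attack on the face anti to the C4 methyl group, which A(1,2) strain with the C5 methyl holds pseudoaxial, so the 4,5-dimethyl groups end up cis. C10 is set by the tether: the chain hangs from the α face of C5, C9 can reach only the α face of the carbonyl, and the ketol is cis-fused with OH syn to the C5 methyl. C–C bond formation at C5 and not C1 is secured by the regiodefined enol ether from step 2. No alkene geometry has to be controlled because the two acetyl groups on C7 are identical: whichever is cis to C5 cyclises and the other becomes the C7 acetyl. The reaction should stop at the ketol because C5 is quaternary and the titanium aldolate is quenched cold, and the C3 acetyl, which is not chelated, should stay un-enolised.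

Step 4
Reactants: 7 (4aS,5S,6S,8aS)-3,6-diacetyl-8a-hydroxy-4a,5-dimethyl-4a,5,6,7,8,8a-hexahydronaphthalen-2(1H)-one
Product: 8 (1R,2S,4aS,8aR)-7-acetyl-4a-hydroxy-1,8a-dimethyl-6-oxo-1,2,3,4,4a,5,6,8a-octahydronaphthalen-2-yl acetate
Conditions: mCPBA, Na2HPO4, CH2Cl2, 0 °C → rt
Reagents that add atoms: 3-chloroperoxybenzoic acid, O=C(OO)c1cccc(Cl)c1
Why: Baeyer–Villiger oxidation; the secondary ring carbon C3 migrates in preference to methyl with retention, turning the acetyl into the 3β-acetate; the C8 and C11 carbonyls are conjugated to the electron-poor C6=C7 bond and should react far more slowly, that alkene is too electron-poor for epoxidation, and C10 is no longer a ketone.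

Step 5
Reactants: 8 (1R,2S,4aS,8aR)-7-acetyl-4a-hydroxy-1,8a-dimethyl-6-oxo-1,2,3,4,4a,5,6,8a-octahydronaphthalen-2-yl acetate
Product: 10 (3S,4R,5R,9R,10R)-3-acetoxy-9,10-epoxy-13-noreremophil-6-ene-8,11-dione (9β,10β-epoxide), via 9α-bromo ketol 9 (not isolated)
Conditions: NBS, NH4OAc (10 mol %), Et2O, 25 °C; then K2CO3, MeCN, 0 → 25 °C
Reagents that add atoms: none
Why: α-Bromination of a ketone through its enol is expected at the ring methylene C9, the more substituted and more readily enolised position, and not at the acetyl methyl; carbonate then closes the epoxide by intramolecular SN2 displacement of bromide by the C10 oxygen, possible only on the β face, and the C9 epimer that cannot close equilibrates through its enolate, so both bromides converge on the 9β,10β-epoxide.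

Step 6
Reactants: 10 (3S,4R,5R,9R,10R)-3-acetoxy-9,10-epoxy-13-noreremophil-6-ene-8,11-dione; 11 (2Z)-2-methylbut-2-enoic acid
Product: 12 (3S,4R,5R,9S,10R)-3-acetoxy-9-[(2Z)-2-methylbut-2-enoyloxy]-10-hydroxy-13-noreremophil-6-ene-8,11-dione (CNP0196241.1)
Conditions: 11 (3 equiv), Cs2CO3 (10 mol %), DMF, 45 °C
Reagents that add atoms: none
Why: SN2 opening of an α,β-epoxy ketone by a carboxylate at the α-keto carbon C9 (C10 is tertiary) with inversion gives the 9α-ester trans to the 10β-hydroxyl; the angelate is the nucleophile and is never activated as an acyl donor, which avoids Z to E isomerisation, and the excess acid protonates the C10 alkoxide at once.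

## Compound list

1 | (3E)-3-methylpent-3-en-2-one | CC(=O)/C(C)=C/C | starting material
2 | tert-butyl(dimethyl){[(3E)-3-methylpenta-1,3-dien-2-yl]oxy}silane | C=C(O[Si](C)(C)C(C)(C)C)/C(C)=C/C | intermediate
3 | but-3-en-2-one | C=CC(C)=O | starting material
4 | 1-[(1S,2S)-4-{[tert-butyl(dimethyl)silyl]oxy}-2,3-dimethylcyclohex-3-en-1-yl]ethan-1-one | C[C@H]1[C@@H](C(C)=O)CCC(O[Si](C)(C)C(C)(C)C)=C1C | intermediate
5 | 3-(ethoxymethylidene)pentane-2,4-dione | CCOC=C(C(C)=O)C(C)=O | starting material
6 | 3-{[(1S,2S,3S)-3-acetyl-1,2-dimethyl-6-oxocyclohexyl]methylidene}pentane-2,4-dione | CC(=O)C(C(C)=O)=C[C@]1(C)[C@@H](C)[C@@H](C(C)=O)CCC1=O | intermediate (not isolated)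
7 | (4aS,5S,6S,8aS)-3,6-diacetyl-8a-hydroxy-4a,5-dimethyl-4a,5,6,7,8,8a-hexahydronaphthalen-2(1H)-one | C1C(=O)C(C(C)=O)=C[C@]2(C)[C@@H](C)[C@@H](C(C)=O)CC[C@]12O | intermediate
8 | (1R,2S,4aS,8aR)-7-acetyl-4a-hydroxy-1,8a-dimethyl-6-oxo-1,2,3,4,4a,5,6,8a-octahydronaphthalen-2-yl acetate | C1C(=O)C(C(C)=O)=C[C@]2(C)[C@@H](C)[C@@H](OC(C)=O)CC[C@]12O | intermediate
9 | (1R,2S,4aR,5S,8aR)-7-acetyl-5-bromo-4a-hydroxy-1,8a-dimethyl-6-oxo-1,2,3,4,4a,5,6,8a-octahydronaphthalen-2-yl acetate (9α-bromo ketol) | Br[C@@H]1C(=O)C(C(C)=O)=C[C@]2(C)[C@@H](C)[C@@H](OC(C)=O)CC[C@]12O | intermediate (not isolated)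
10 | (3S,4R,5R,9R,10R)-3-acetoxy-9,10-epoxy-13-noreremophil-6-ene-8,11-dione (9β,10β-epoxide) | O=C1C(C(C)=O)=C[C@]2(C)[C@@H](C)[C@@H](OC(C)=O)CC[C@@]23O[C@H]31 | intermediate
11 | (2Z)-2-methylbut-2-enoic acid (angelic acid) | C/C=C(/C)C(=O)O | starting material
12 | (3S,4R,5R,9S,10R)-3-acetoxy-9-[(2Z)-2-methylbut-2-enoyloxy]-10-hydroxy-13-noreremophil-6-ene-8,11-dione | C/C=C(/C)C(=O)O[C@@H]1C(=O)C(C(C)=O)=C[C@]2(C)[C@@H](C)[C@@H](OC(C)=O)CC[C@]12O | target

## Step count and risks

Total step count: 6. Longest linear sequence: 6 steps (1 to 12). Every carbon of 12 comes from 1, 3, 5 and 11.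

**Step 3 (key step).**
- What may go wrong: competing O-alkenylation, reversible cyclobutane formation or protodesilylation at the hindered tetrasubstituted enol ether; retro-addition before ethoxide is lost; dehydration of the titanium aldolate to the cross-conjugated dienone on warming.
- Fallback, from 4 back to 7: a TMSOTf-catalysed Mukaiyama reaction of 4 with trimethyl orthoformate, a very well-precedented way to a quaternary α-centre, gives the keto acetal F1. Mild aqueous acid frees the keto aldehyde F2. Knoevenagel condensation of F2 with pentane-2,4-dione (TiCl4, pyridine) gives 6, which is closed to 7 with the amine as in step 3.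

**Step 5.**
- What may go wrong: enolisation toward the acetyl methyl C12 competes with enolisation toward C9, leading to bromination at C12 or double bromination; acid-promoted dehydration of the ketol.
- Fallback, from 4 back to 10: the C7 carbonyl is carried as a thioester with no α-hydrogen.
  - The thioester reagent F3 is made from S-ethyl 3-oxobutanethioate, triethyl orthoformate and acetic anhydride.
  - Annulation of 4 with F3 under the conditions of step 3 gives the thioester ketol F4. Its alkene isomers equilibrate by reversible conjugate addition and only the acetyl arm can cyclise.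
  - Baeyer–Villiger oxidation as in step 4 gives the acetate F5.
  - Bromination, now possible only at C9, gives the bromide F6, and carbonate closes it to the epoxy thioester F7.
  - Fukuyama coupling of F7 (MeZnI, PdCl2(PPh3)2) turns the thioester into the C7 acetyl group and gives 10.

**Step 6.**
- What may go wrong: slow SN2 attack at the hindered C9, and at the temperature then needed base-mediated loss of water across C9–C10 or retro-aldol opening of the product.
- Fallback, from 10 back to 12: the ester bond is made by acylation instead. Opening of 10 with the smaller caesium formate at lower temperature gives the 9α-formate F8. Selective methanolysis (KHCO3, MeOH, 0 °C) gives the 9α,10β-diol F9. The secondary hydroxyl of F9 is acylated with the preformed mixed anhydride of 11 and 2,4,6-trichlorobenzoyl chloride (Et3N, toluene, no DMAP) to give 12.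

**Step 2.**
- What may go wrong: poor facial or endo selectivity, a stepwise Mukaiyama–Michael pathway that erodes the C3/C4 relationship, or the opposite sense of induction.
- Fallback, from 2 back to 4: auxiliary control. Et2AlCl-promoted Diels–Alder reaction of 2 with (R)-4-benzyl-3-(prop-2-enoyl)oxazolidin-2-one gives the imide F10; the auxiliary shields the Si face of C-α. Transamination (MeNHOMe·HCl, AlMe3) gives the Weinreb amide F11, and MeMgBr converts F11 into 4.

## Further compounds

F1 | step 3 | (2S,3S,4S)-4-acetyl-2-(dimethoxymethyl)-2,3-dimethylcyclohexan-1-one | COC(OC)[C@]1(C)[C@@H](C)[C@@H](C(C)=O)CCC1=O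
F2 | step 3 | (1S,2S,3S)-3-acetyl-1,2-dimethyl-6-oxocyclohexane-1-carbaldehyde | O=C[C@]1(C)[C@@H](C)[C@@H](C(C)=O)CCC1=O
F3 | step 5 | S-ethyl 2-(ethoxymethylidene)-3-oxobutanethioate | CCOC=C(C(C)=O)C(=O)SCC
F4 | step 5 | S-ethyl (4aS,5S,6S,8aS)-6-acetyl-8a-hydroxy-4a,5-dimethyl-2-oxo-1,2,4a,5,6,7,8,8a-octahydronaphthalene-3-carbothioate | C1C(=O)C(C(=O)SCC)=C[C@]2(C)[C@@H](C)[C@@H](C(C)=O)CC[C@]12O
F5 | step 5 | S-ethyl (4aR,5R,6S,8aS)-6-acetoxy-8a-hydroxy-4a,5-dimethyl-2-oxo-1,2,4a,5,6,7,8,8a-octahydronaphthalene-3-carbothioate | C1C(=O)C(C(=O)SCC)=C[C@]2(C)[C@@H](C)[C@@H](OC(C)=O)CC[C@]12O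
F6 | step 5 | 9α-bromo derivative of F5 (eremophilane numbering; 3S,4R,5R,9S,10R) | Br[C@@H]1C(=O)C(C(=O)SCC)=C[C@]2(C)[C@@H](C)[C@@H](OC(C)=O)CC[C@]12O
F7 | step 5 | 9β,10β-epoxy thioester (eremophilane numbering; 3S,4R,5R,9R,10R) | O=C1C(C(=O)SCC)=C[C@]2(C)[C@@H](C)[C@@H](OC(C)=O)CC[C@@]23O[C@H]31
F8 | step 6 | (3S,4R,5R,9S,10R)-3-acetoxy-9-formyloxy-10-hydroxy-13-noreremophil-6-ene-8,11-dione | O=CO[C@@H]1C(=O)C(C(C)=O)=C[C@]2(C)[C@@H](C)[C@@H](OC(C)=O)CC[C@]12O
F9 | step 6 | (3S,4R,5R,9S,10R)-3-acetoxy-9,10-dihydroxy-13-noreremophil-6-ene-8,11-dione | O[C@@H]1C(=O)C(C(C)=O)=C[C@]2(C)[C@@H](C)[C@@H](OC(C)=O)CC[C@]12O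
F10 | step 2 | (4R)-4-benzyl-3-{[(1S,2S)-4-{[tert-butyl(dimethyl)silyl]oxy}-2,3-dimethylcyclohex-3-en-1-yl]carbonyl}-1,3-oxazolidin-2-one | C[C@H]1[C@@H](C(=O)N2[C@H](Cc3ccccc3)COC2=O)CCC(O[Si](C)(C)C(C)(C)C)=C1C
F11 | step 2 | (1S,2S)-4-{[tert-butyl(dimethyl)silyl]oxy}-N-methoxy-N,2,3-trimethylcyclohex-3-ene-1-carboxamide | C[C@H]1[C@@H](C(=O)N(C)OC)CCC(O[Si](C)(C)C(C)(C)C)=C1C
A1 | alternative 1 | 2-methylcyclohexane-1,3-dione | CC1C(=O)CCCC1=O
A2 | alternative 1 | (S)-Wieland–Miescher ketone, (8aS)-8a-methyl-3,4,8,8a-tetrahydronaphthalene-1,6(2H,7H)-dione | O=C1CC[C@]2(C)C(=O)CCCC2=C1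
A3 | alternative 2 | 2-methoxy-5-methylcyclohexa-2,5-diene-1,4-dione | COC1=CC(=O)C(C)=CC1=O
A4 | alternative 2 | tert-butyl(dimethyl){[(3Z)-penta-1,3-dien-3-yl]oxy}silane | C=C/C(O[Si](C)(C)C(C)(C)C)=C/C
A5 | alternative 2 | cis-fused endo adduct of A3 and A4 (4-epi series; eremophilane C4 methyl anti to C5 methyl) | O=C1C(OC)=CC(=O)[C@]2(C)[C@H](C)C(O[Si](C)(C)C(C)(C)C)=CC[C@H]12
A6 | alternative 3 | (2R,3S)-3-(acetyloxy)-5-(4-acetyl-5-hydroxy-2-methylphenyl)pentan-2-yl methanesulfonate | CC(=O)c1cc(C)c(CC[C@H](OC(C)=O)[C@@H](C)OS(C)(=O)=O)cc1O
A7 | alternative 3 | (3S,4R,5R)-3-acetoxy-13-noreremophila-6,9-diene-8,11-dione | CC(=O)C1=C[C@]2(C)[C@@H](C)[C@@H](OC(C)=O)CCC2=CC1=O
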